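**Plan**

- Ring numbering used here: C1 (C=O between C–OH and C–H), C2 (C–OH), C3 (C–docosyl), C4 (C=O), C5 (C–OMe), C6 (C–H).
- Retrosynthesis: the C2 hydroxyl is masked as a tert-butyl ether; ring bond C4–C5 is cut and C1 is joined to C4, contracting the quinone ring to a cyclobutenone (C1–C4) that carries OH and a methoxyethynyl group (C6≡C5–OMe) on C1; then C1–C6 is cut (acetylide + cyclobutenedione) and C3–docosyl is cut (Grignard reagent + di-tert-butyl squarate).
- Enabling feature: C1–C2–C3–C4 is a squaric acid pattern (two carbonyl carbons joined through an oxygenated and an alkylated sp2 carbon), and C5(OMe)=C6H is an ynol ether at the oxidation level of the quinone, so a 4-alkynyl-4-hydroxycyclobutenone already holds all six ring carbons.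
- Forward: the four-membered ring is bought; docosyl is joined to C3; methoxyacetylide is joined to C1; a thermal two-carbon ring expansion forms C4–C5 and gives the six-membered quinone ring; the tert-butyl group is removed.
- Stereochemistry: the target has no stereocentre and no stereogenic double bond; the carbinol centre of the cyclobutenone is racemic and is erased in the ring expansion; the substitution pattern follows from the order of the two carbonyl additions.

Key step: step 4

Remark: di-tert-butyl squarate is taken as a catalogue squaric ester, like its dimethyl, diethyl and diisopropyl relatives.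

**Step 1**
Reactants: 1 1-bromodocosane; 2 di-tert-butyl squarate (3,4-di-tert-butoxycyclobut-3-ene-1,2-dione)
Product: 6 3-tert-butoxy-4-docosylcyclobut-3-ene-1,2-dione, via docosylmagnesium bromide 3 (not isolated), via bromomagnesium alkoxide adduct 4 (not isolated), via trifluoroacetate ester 5 (not isolated)
Conditions: Mg turnings, cat. I2, THF, 45 °C; warm solution added to 2, THF, −78 → −40 °C; (CF3CO)2O, −78 → 0 °C; aq NaHCO3
Reagents that add atoms: none
Why: The Grignard reagent should add 1,2 to one squarate carbonyl, and O-trifluoroacetylation of the alkoxide, ionisation to the alkoxy-stabilised cyclobutenyl cation and loss of the tert-butyl cation as 2-methylpropene from the neighbouring oxocarbenium carbon transpose the carbonyl (the standard squarate to 3-alkoxy-4-alkylcyclobutenedione sequence), with no stereocentre left in the product.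

**Step 2**
Reactants: 7 2-chloro-1,1-dimethoxyethane (chloroacetaldehyde dimethyl acetal)
Product: 9 methoxyacetylene (methoxyethyne), via sodium methoxyacetylide 8 (not isolated)
Conditions: NaNH2 (3 equiv), liq. NH3, −33 °C; NH3 evaporated; cold sat. aq NaCl, −70 °C; distilled through CaCl2 into THF at −78 °C
Reagents that add atoms: none
Why: Two base-induced eliminations (methanol, then hydrogen chloride) from the chloroacetal with NaNH2 are the classical ynol ether synthesis, and the product is held as its sodium acetylide until the cold aqueous quench, so no over-reaction should occur.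

**Step 3**
Reactants: 6 3-tert-butoxy-4-docosylcyclobut-3-ene-1,2-dione; 9 methoxyacetylene
Product: 11 3-tert-butoxy-2-docosyl-4-hydroxy-4-(methoxyethynyl)cyclobut-2-en-1-one (racemic), via lithium methoxyacetylide 10 (not isolated)
Conditions: 9 (1.3 equiv), n-BuLi (1.2 equiv), THF, −78 °C; then 6 in THF, −78 °C; sat. aq NH4Cl at −78 °C; rapid filtration through Et3N-washed silica
Reagents that add atoms: none
Why: Lithium acetylide 1,2-addition should take place at the ketone-like carbonyl flanked by the tert-butoxy-bearing carbon and not at the other carbonyl, which is deactivated as a vinylogous ester, as is general for 3-alkoxy-4-alkylcyclobutenediones; the new carbinol centre forms racemic and is erased in step 4.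

**Step 4**
Reactants: 11 3-tert-butoxy-2-docosyl-4-hydroxy-4-(methoxyethynyl)cyclobut-2-en-1-one
Product: 14 2-tert-butoxy-3-docosyl-5-methoxycyclohexa-2,5-diene-1,4-dione, via enynylketene 12 (not isolated), via aryl phenoxyl diradical 13 (not isolated)
Conditions: degassed toluene (0.02 M), 110 °C, dark
Reagents that add atoms: none
Why: Heating should open the cyclobutenone by conrotatory 4π-electrocyclic cleavage of the bond between the carbonyl carbon and the carbinol carbon, the donor hydroxyl turning outward so that the methoxyethynyl group lies cis to the ketene in enynylketene 12; the ketene carbon then bonds to the distal, methoxy-bearing alkyne carbon to give diradical 13 (phenoxyl oxygen plus a σ-radical on the proximal alkyne carbon), and transfer of the hydroxyl hydrogen to that carbon gives the quinone. The closest known reaction type is the Moore rearrangement of 4-alkynyl-4-hydroxycyclobutenones to 1,4-benzoquinones. The one ring that closes, the six-membered quinone ring, closes in the 6-endo-dig mode with respect to the alkyne, which makes the net change a two-carbon expansion of the four-membered ring. No stereocentre is formed, and the racemic carbinol centre of 11 is lost. The selectivity needed is six- over five-membered closure (5-exo-dig attack at the proximal alkyne carbon would give an alkylidenecyclopentenedione); a methoxy group, unlike aryl, silyl or ester groups, does not stabilise the linear vinyl radical of the five-membered path, and the placing of docosyl and methoxy on either side of the same carbonyl is fixed by the constitution of 11.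

**Step 5**
Reactants: 14 2-tert-butoxy-3-docosyl-5-methoxycyclohexa-2,5-diene-1,4-dione
Product: 15 3-docosyl-2-hydroxy-5-methoxycyclohexa-2,5-diene-1,4-dione (target)
Conditions: CF3CO2H, CH2Cl2, 0 °C → rt
Reagents that add atoms: none
Why: Acidolysis of the tert-butyl vinylogous ester by the E1 path (tert-butyl cation, then 2-methylpropene) should free the C2 hydroxyl, while the C5 methyl vinylogous ester has no such path and is not hydrolysed by anhydrous acid.

**Compound list**

1 | 1-bromodocosane | CCCCCCCCCCCCCCCCCCCCCCBr | starting material
2 | di-tert-butyl squarate (3,4-di-tert-butoxycyclobut-3-ene-1,2-dione) | CC(C)(C)OC1=C(OC(C)(C)C)C(=O)C1=O | starting material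
3 | docosylmagnesium bromide | CCCCCCCCCCCCCCCCCCCCCC[Mg]Br | intermediate
4 | bromomagnesium 2,3-di-tert-butoxy-1-docosyl-4-oxocyclobut-2-en-1-olate (racemic) | CCCCCCCCCCCCCCCCCCCCCCC1(O[Mg]Br)C(OC(C)(C)C)=C(OC(C)(C)C)C1=O | intermediate
5 | 2,3-di-tert-butoxy-1-docosyl-4-oxocyclobut-2-en-1-yl trifluoroacetate (racemic) | CCCCCCCCCCCCCCCCCCCCCCC1(OC(=O)C(F)(F)F)C(OC(C)(C)C)=C(OC(C)(C)C)C1=O | intermediate
6 | 3-tert-butoxy-4-docosylcyclobut-3-ene-1,2-dione | CCCCCCCCCCCCCCCCCCCCCCC1=C(OC(C)(C)C)C(=O)C1=O | intermediate
7 | 2-chloro-1,1-dimethoxyethane | COC(CCl)OC | starting material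
8 | sodium methoxyacetylide | COC#C[Na] | intermediate
9 | methoxyacetylene (methoxyethyne) | COC#C | intermediate
10 | lithium methoxyacetylide | COC#C[Li] | intermediate
11 | 3-tert-butoxy-2-docosyl-4-hydroxy-4-(methoxyethynyl)cyclobut-2-en-1-one (racemic) | CCCCCCCCCCCCCCCCCCCCCCC1=C(OC(C)(C)C)C(O)(C#COC)C1=O | intermediate
12 | (3Z)-3-tert-butoxy-2-docosyl-4-hydroxy-6-methoxyhexa-1,3-dien-5-yn-1-one (enynylketene) | CCCCCCCCCCCCCCCCCCCCCCC(=C=O)/C(OC(C)(C)C)=C(/O)C#COC | intermediate
13 | aryl phenoxyl diradical (oxyl on the former ketene carbon, carbon radical on the former proximal alkyne carbon; ring bearing docosyl, tert-butoxy, hydroxy and methoxy) | CCCCCCCCCCCCCCCCCCCCCCc1c(OC(C)(C)C)c(O)[c]c(OC)c1[O] | intermediate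
14 | 2-tert-butoxy-3-docosyl-5-methoxycyclohexa-2,5-diene-1,4-dione | CCCCCCCCCCCCCCCCCCCCCCC1=C(OC(C)(C)C)C(=O)C=C(OC)C1=O | intermediate
15 | 3-docosyl-2-hydroxy-5-methoxycyclohexa-2,5-diene-1,4-dione | CCCCCCCCCCCCCCCCCCCCCCC1=C(O)C(=O)C=C(OC)C1=O | target

**Count**

Total steps: 5. Longest linear sequence: 4 (steps 1, 3, 4, 5; step 2 makes the alkyne partner on a side branch).

**Steps most likely to fail**

1. Step 4. The enynylketene may close at the proximal alkyne carbon (five-membered path) in competition with quinone formation, and the tert-butyl group may be lost thermally before the rearrangement is complete. Fallback: setting out from 11, semi-hydrogenation of the ynol ether (H2, Pd on CaCO3 poisoned with Pb(OAc)2, quinoline, EtOAc with a trace of Et3N, 0 °C) should give 3-tert-butoxy-2-docosyl-4-hydroxy-4-[(Z)-2-methoxyethenyl]cyclobut-2-en-1-one F1. Thermolysis of F1 (toluene, 110 °C) follows the purely pericyclic alkenyl variant of the same ring expansion, which has no diradical and so no choice of ring size: 4π opening to the dienylketene (3Z,5Z)-3-tert-butoxy-2-docosyl-4-hydroxy-6-methoxyhexa-1,3,5-trien-1-one F2, 6π electrocyclisation to 3-tert-butoxy-2-docosyl-4-hydroxy-6-methoxycyclohexa-2,4-dien-1-one F3, and tautomerisation to the hydroquinone 2-tert-butoxy-3-docosyl-5-methoxybenzene-1,4-diol F4. Oxidation of F4 with Ag2O (Et2O, rt) comes back to the route at 14.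

2. Step 3. The alkoxyethynyl carbinol may collapse on work-up or on silica (acid-induced Meyer–Schuster-type rearrangement or hydration of the ynol ether), and the acetylide may attack the vinylogous ester instead of the ketone-like carbonyl. Fallback: setting out from 6, HC≡CMgBr (THF, −78 °C) should give the robust carbinol 3-tert-butoxy-2-docosyl-4-ethynyl-4-hydroxycyclobut-2-en-1-one F5. Thermolysis (p-xylene, 138 °C) through the enynylketene (3Z)-3-tert-butoxy-2-docosyl-4-hydroxyhexa-1,3-dien-5-yn-1-one F6 and the corresponding aryl phenoxyl diradical F7 should give 2-tert-butoxy-3-docosylcyclohexa-2,5-diene-1,4-dione F8, terminal alkynes being reliable for six-membered closure. The methoxy group is then brought in after the ring expansion: ZnCl2-promoted conjugate addition of methanol (MeOH/CH2Cl2, rt) at C5, the position β to the more electrophilic C1 carbonyl, gives the hydroquinone F4, and Ag2O in the same flask oxidises it, which comes back to the route at 14.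

3. Step 2. The volatile, polymerisation-prone ynol ether may be lost on distillation, and ammonia or moisture carried over would attack the vinylogous ester of 6 in step 3. Fallback: setting out from 7, LiNEt2 (3 equiv, THF, −78 → 0 °C) should effect the same eliminations in one flask, by way of 1-chloro-2-methoxyethene F9 and then 9 in solution, and deprotonate 9 as it forms; this comes back to the route at 10, which is cooled to −78 °C before 6 is added. The diethylamine and lithium methoxide left in the flask are the liability of this variant (both can exchange the tert-butoxy group of 6), which is why it is not the first choice.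

**Further compounds**

F1 | step 4 | 3-tert-butoxy-2-docosyl-4-hydroxy-4-[(Z)-2-methoxyethenyl]cyclobut-2-en-1-one (racemic) | CCCCCCCCCCCCCCCCCCCCCCC1=C(OC(C)(C)C)C(O)(/C=C\OC)C1=O
F2 | step 4 | (3Z,5Z)-3-tert-butoxy-2-docosyl-4-hydroxy-6-methoxyhexa-1,3,5-trien-1-one | CCCCCCCCCCCCCCCCCCCCCCC(=C=O)/C(OC(C)(C)C)=C(/O)\C=C/OC
F3 | step 4 | 3-tert-butoxy-2-docosyl-4-hydroxy-6-methoxycyclohexa-2,4-dien-1-one (racemic) | CCCCCCCCCCCCCCCCCCCCCCC1=C(OC(C)(C)C)C(O)=CC(OC)C1=O
F4 | step 4 | 2-tert-butoxy-3-docosyl-5-methoxybenzene-1,4-diol | CCCCCCCCCCCCCCCCCCCCCCc1c(OC(C)(C)C)c(O)cc(OC)c1O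
F5 | step 3 | 3-tert-butoxy-2-docosyl-4-ethynyl-4-hydroxycyclobut-2-en-1-one (racemic) | CCCCCCCCCCCCCCCCCCCCCCC1=C(OC(C)(C)C)C(O)(C#C)C1=O
F6 | step 3 | (3Z)-3-tert-butoxy-2-docosyl-4-hydroxyhexa-1,3-dien-5-yn-1-one | CCCCCCCCCCCCCCCCCCCCCCC(=C=O)/C(OC(C)(C)C)=C(/O)C#C
F7 | step 3 | aryl phenoxyl diradical (ring bearing docosyl, tert-butoxy and hydroxy) | CCCCCCCCCCCCCCCCCCCCCCc1c(OC(C)(C)C)c(O)[c]cc1[O]
F8 | step 3 | 2-tert-butoxy-3-docosylcyclohexa-2,5-diene-1,4-dione | CCCCCCCCCCCCCCCCCCCCCCC1=C(OC(C)(C)C)C(=O)C=CC1=O
F9 | step 2 | 1-chloro-2-methoxyethene (mixture of geometric isomers) | COC=CCl
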